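**Retrosynthetic overview**
1. The ester C–O bond is formed last: linoleic acid plus the (2E,6E)-C20 dienol.
2. Feature: with the alcohol chain numbered from OCH2 = C1 to C9 = the CH2 on ring carbon r1, the C4–C5 single bond joins two allylic CH2 groups, C4 beside the (E)-C2=C3 alkene and C5 beside the (E)-C6=C7 alkene. It is cut into a ring-bearing C15 allylic phenyl sulfone (carbanion at C5) and a C5 (E)-allylic bromide (electrophile at C4), each with its alkene geometry already in place; the sulfonyl group is removed after the union.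
3. C15 sulfone: from (S)-α-ionone by 1,4-reduction, methyl ketone to terminal alkyne, zirconium-catalysed methylalumination with formaldehyde capture (sets C6=C7 as E), bromide, sulfinate.
4. C5 bromide: from prenol by silylation, SeO2 oxidation of the (E)-methyl group and Appel bromination.
5. No ring is formed in the route: the 2,6,6-trimethylcyclohex-2-ene ring and its stereocentre r1 (S) come with α-ionone, whose racemate is resolved in the first step.

Key step: step 10

Assumption: racemic α-ionone is taken to be separable on a preparative polysaccharide chiral phase, and the levorotatory enantiomer is the (S)-enantiomer, which has the spatial arrangement at r1 that the target needs.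

**Route**

Step 1
Reactants: 1 racemic α-ionone [(E)-4-(2,6,6-trimethylcyclohex-2-en-1-yl)but-3-en-2-one]
Product: 2 (S)-(−)-α-ionone
Conditions: preparative SFC on amylose tris(3,5-dimethylphenylcarbamate)-coated silica, CO2/MeOH, 35 °C; levorotatory fraction kept
Reagents that add atoms: none
Why: Resolution by chromatography on a chiral stationary phase, in which the enantiomers bind the carbamate-derivatised amylose as diastereomeric complexes and elute apart, so the ring stereocentre (S) of the whole route is fixed here by selection of a fraction and not by a reaction.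

Step 2
Reactants: 2 (S)-(−)-α-ionone
Product: 4 (S)-4-(2,6,6-trimethylcyclohex-2-en-1-yl)butan-2-one, via triethylsilyl enol ether 3 (not isolated)
Conditions: Et3SiH (1.2 equiv), RhCl(PPh3)3 (0.5 mol%), PhMe, 50 °C; then K2CO3, MeOH/H2O, rt
Reagents that add atoms: none
Why: Rhodium-catalysed 1,4-hydrosilylation of the enone (a monohydrosilane places Si on oxygen and H on the β-carbon) followed by solvolysis of the silyl enol ether gives the saturated ketone under near-neutral conditions, so no dienolate forms through the γ-position and the ring stereocentre and the trisubstituted ring alkene are left alone.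

Step 3
Reactants: 4 (S)-4-(2,6,6-trimethylcyclohex-2-en-1-yl)butan-2-one
Product: 6 (S)-4-(2,6,6-trimethylcyclohex-2-en-1-yl)but-1-yne, via enol diethyl phosphate 5 (not isolated)
Conditions: LiN(i-Pr)2 (1.05 equiv), THF, −78 °C; ClP(O)(OEt)2 (1.1 equiv), −78 °C → rt; then LiN(i-Pr)2 (2.3 equiv), THF, −78 °C → rt; H2O
Reagents that add atoms: none
Why: Methyl ketone to terminal alkyne by enol phosphate elimination: kinetic deprotonation at CH3, O-phosphorylation of the enolate, and base-induced β-elimination of diethyl phosphate, with the product held as its lithium acetylide so that it should not isomerise to an allene or internal alkyne.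

Step 4
Reactants: 6 (S)-4-(2,6,6-trimethylcyclohex-2-en-1-yl)but-1-yne
Product: 9 (S,E)-3-methyl-5-(2,6,6-trimethylcyclohex-2-en-1-yl)pent-2-en-1-ol, via alkenyldimethylalane 7 (not isolated), via lithium alkenylaluminate 8 (not isolated)
Conditions: Me3Al (2.0 equiv), Cp2ZrCl2 (0.25 equiv), CH2Cl2, 0 °C → rt; volatiles removed, hexane; n-BuLi (1.0 equiv), 0 °C; (CH2O)n (3 equiv), THF, rt; aq. potassium sodium tartrate
Reagents that add atoms: trimethylaluminium, C[Al](C)C; paraformaldehyde (reacts as formaldehyde), C=O
Why: Negishi zirconium-catalysed carboalumination adds CH3 and Al syn across the terminal alkyne with Al on the terminal carbon, and the derived aluminate transfers its alkenyl group to formaldehyde with retention, which fixes the C6=C7 alkene as E.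

Step 5
Reactants: 9 (S,E)-3-methyl-5-(2,6,6-trimethylcyclohex-2-en-1-yl)pent-2-en-1-ol
Product: 10 (S,E)-1-bromo-3-methyl-5-(2,6,6-trimethylcyclohex-2-en-1-yl)pent-2-ene
Conditions: PBr3 (0.4 equiv), pyridine (cat.), Et2O, −10 → 0 °C, dark; used crude
Reagents that add atoms: phosphorus tribromide, BrP(Br)Br
Why: Bromination of a primary allylic alcohol with PBr3 (SN2 displacement on the bromophosphite), as in the preparation of geranyl and farnesyl bromides; the low temperature should keep the E geometry and avoid HBr addition to the ring alkene.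

Step 6
Reactants: 10 (S,E)-1-bromo-3-methyl-5-(2,6,6-trimethylcyclohex-2-en-1-yl)pent-2-ene; 11 sodium benzenesulfinate
Product: 12 (S,E)-[3-methyl-5-(2,6,6-trimethylcyclohex-2-en-1-yl)pent-2-en-1-yl] phenyl sulfone
Conditions: DMF, 0 °C → rt
Reagents that add atoms: none
Why: SN2 S-alkylation of the ambident sulfinate anion by the primary allylic bromide, the standard preparation of prenyl-type phenyl sulfones, which keeps the E geometry.

Step 7
Reactants: 13 3-methylbut-2-en-1-ol (prenol)
Product: 14 tert-butyldimethyl[(3-methylbut-2-en-1-yl)oxy]silane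
Conditions: TBSCl (1.1 equiv), imidazole (2 equiv), CH2Cl2, 0 °C → rt
Reagents that add atoms: tert-butyldimethylsilyl chloride, CC(C)(C)[Si](C)(C)Cl
Why: Imidazole-promoted silylation of a primary alcohol (silyl ether protection).

Step 8
Reactants: 14 tert-butyldimethyl[(3-methylbut-2-en-1-yl)oxy]silane
Product: 16 (E)-4-[(tert-butyldimethylsilyl)oxy]-2-methylbut-2-en-1-ol, via over-oxidised enal 15 (not isolated)
Conditions: SeO2 (0.3 equiv), t-BuOOH (2.5 equiv, in decane), CH2Cl2, 0 °C → rt; then NaBH4, MeOH, 0 °C
Reagents that add atoms: selenium dioxide (delivers the oxygen), O=[Se]=O; tert-butyl hydroperoxide (terminal oxidant that restores it), CC(C)(C)OO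
Why: Selenium dioxide allylic oxidation (ene reaction then 2,3-sigmatropic shift) attacks the methyl group trans to the CH2O chain on the more substituted alkene carbon and so gives the (E)-allylic alcohol, while the borohydride treatment returns the part that went on to enal 15 by 1,2-reduction.

Step 9
Reactants: 16 (E)-4-[(tert-butyldimethylsilyl)oxy]-2-methylbut-2-en-1-ol
Product: 17 (E)-[(4-bromo-3-methylbut-2-en-1-yl)oxy](tert-butyl)dimethylsilane
Conditions: CBr4 (1.2 equiv), PPh3 (1.25 equiv), CH2Cl2, 0 °C
Reagents that add atoms: carbon tetrabromide, BrC(Br)(Br)Br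
Why: Appel reaction of a primary allylic alcohol under neutral conditions, which leaves the silyl ether and the alkene geometry intact.

Step 10
Reactants: 12 (S,E)-[3-methyl-5-(2,6,6-trimethylcyclohex-2-en-1-yl)pent-2-en-1-yl] phenyl sulfone; 17 (E)-[(4-bromo-3-methylbut-2-en-1-yl)oxy](tert-butyl)dimethylsilane
Product: 19 tert-butyldimethyl{[(2E,6E)-3,7-dimethyl-5-(phenylsulfonyl)-9-[(S)-2,6,6-trimethylcyclohex-2-en-1-yl]nona-2,6-dien-1-yl]oxy}silane (mixture of C5 epimers), via lithiated sulfone 18 (not isolated)
Conditions: n-BuLi (1.05 equiv), THF, −78 °C, 30 min; then 17 (1.1 equiv) in THF, −78 → −20 °C; aq. NH4Cl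
Reagents that add atoms: none
Why: n-BuLi removes one proton from the CH2 of 12 that lies between the sulfonyl group and the C6=C7 alkene, giving the sulfonyl-stabilised allyl anion 18 with its charge and lithium at the carbon next to sulfur. This carbanion displaces bromide from the primary allylic CH2Br (C4) of 17 by direct SN2 attack and so forms the C4–C5 single bond, the classical sulfone alkylation used to join prenyl units head to tail. No ring is closed. The one new stereocentre, C5 carrying the sulfonyl group, is not controlled (the ring centre is four bonds away) and need not be, because C5 becomes CH2 in step 11; the ring centre (S) and both alkene geometries are not touched. Two selectivities are needed: alkylation at the α- and not the γ-carbon of the allyl anion, secured by the sulfonyl group that holds the charge next to sulfur and by the fully substituted γ-carbon C7; and direct instead of allylically transposed attack on the bromide, secured by the unhindered primary CH2Br set against a hindered trisubstituted alkene terminus. Addition at −78 °C with a slight excess of 17 and no excess base should limit a second alkylation of the more hindered, less acidic product.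

Step 11
Reactants: 19 C5-phenylsulfonyl (2E,6E)-dienyl silyl ether
Product: 20 tert-butyldimethyl{[(2E,6E)-3,7-dimethyl-9-[(S)-2,6,6-trimethylcyclohex-2-en-1-yl]nona-2,6-dien-1-yl]oxy}silane
Conditions: LiBHEt3 (2.5 equiv), PdCl2(dppp) (5 mol%; dppp = 1,3-bis(diphenylphosphino)propane), THF, 0 °C
Reagents that add atoms: none
Why: Palladium-catalysed reductive desulfonylation, in which zerovalent palladium (formed from PdCl2(dppp) by the hydride) ionises the allylic C–S bond to a π-allylpalladium sulfinate and LiBHEt3 delivers hydride to the less substituted terminus C5, so that C6=C7 should stay in place and stay E while the silyl ether and the other alkenes are inert to the borohydride.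

Step 12
Reactants: 20 (2E,6E)-dienyl silyl ether
Product: 21 (2E,6E)-3,7-dimethyl-9-[(S)-2,6,6-trimethylcyclohex-2-en-1-yl]nona-2,6-dien-1-ol
Conditions: Bu4NF (1.2 equiv), THF, 0 °C → rt
Reagents that add atoms: none
Why: Fluoride-induced cleavage of the Si–O bond (desilylation), to which the alkenes and the ring stereocentre are inert.

Step 13
Reactants: 21 (2E,6E)-3,7-dimethyl-9-[(S)-2,6,6-trimethylcyclohex-2-en-1-yl]nona-2,6-dien-1-ol; 22 linoleic acid [(9Z,12Z)-octadeca-9,12-dienoic acid]
Product: 24 (2E,6E)-3,7-dimethyl-9-[(S)-2,6,6-trimethylcyclohex-2-en-1-yl]nona-2,6-dien-1-yl (9Z,12Z)-octadeca-9,12-dienoate (CNP0369707.1), via O-acylisourea 23 (not isolated)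
Conditions: DCC (1.2 equiv), DMAP (0.1 equiv), CH2Cl2, 0 °C → rt, under argon
Reagents that add atoms: none
Why: Steglich esterification, in which the acid is activated as the O-acylisourea and DMAP passes the acyl group to the primary allylic alcohol under neutral conditions that should leave the skipped (Z,Z)-diene and the three other alkenes unisomerised.

**Compound list**
1 | α-ionone, racemic, (E)-4-(2,6,6-trimethylcyclohex-2-en-1-yl)but-3-en-2-one | CC(=O)/C=C/C1C(C)=CCCC1(C)C | starting material
2 | (S)-(−)-α-ionone, (S,E)-4-(2,6,6-trimethylcyclohex-2-en-1-yl)but-3-en-2-one | CC(=O)/C=C/[C@@H]1C(C)=CCCC1(C)C | intermediate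
3 | triethyl{[(S)-4-(2,6,6-trimethylcyclohex-2-en-1-yl)but-2-en-2-yl]oxy}silane, E/Z mixture at the enol ether (not isolated) | CC[Si](CC)(CC)OC(C)=CC[C@@H]1C(C)=CCCC1(C)C | intermediate
4 | (S)-4-(2,6,6-trimethylcyclohex-2-en-1-yl)butan-2-one | CC(=O)CC[C@@H]1C(C)=CCCC1(C)C | intermediate
5 | diethyl (S)-4-(2,6,6-trimethylcyclohex-2-en-1-yl)but-1-en-2-yl phosphate (not isolated) | C=C(OP(=O)(OCC)OCC)CC[C@@H]1C(C)=CCCC1(C)C | intermediate
6 | (S)-4-(2,6,6-trimethylcyclohex-2-en-1-yl)but-1-yne | C#CCC[C@@H]1C(C)=CCCC1(C)C | intermediate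
7 | dimethyl[(S,E)-2-methyl-4-(2,6,6-trimethylcyclohex-2-en-1-yl)but-1-en-1-yl]alane (not isolated) | C[Al](C)/C=C(\C)CC[C@@H]1C(C)=CCCC1(C)C | intermediate
8 | lithium butyldimethyl[(S,E)-2-methyl-4-(2,6,6-trimethylcyclohex-2-en-1-yl)but-1-en-1-yl]aluminate (not isolated) | [Li+].CCCC[Al-](C)(C)/C=C(\C)CC[C@@H]1C(C)=CCCC1(C)C | intermediate
9 | (S,E)-3-methyl-5-(2,6,6-trimethylcyclohex-2-en-1-yl)pent-2-en-1-ol | OC/C=C(\C)CC[C@@H]1C(C)=CCCC1(C)C | intermediate
10 | (S,E)-1-bromo-3-methyl-5-(2,6,6-trimethylcyclohex-2-en-1-yl)pent-2-ene | BrC/C=C(\C)CC[C@@H]1C(C)=CCCC1(C)C | intermediate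
11 | sodium benzenesulfinate | [Na+].[O-]S(=O)c1ccccc1 | starting material
12 | (S,E)-[3-methyl-5-(2,6,6-trimethylcyclohex-2-en-1-yl)pent-2-en-1-yl] phenyl sulfone | O=S(=O)(c1ccccc1)C/C=C(\C)CC[C@@H]1C(C)=CCCC1(C)C | intermediate
13 | 3-methylbut-2-en-1-ol (prenol) | CC(C)=CCO | starting material
14 | tert-butyldimethyl[(3-methylbut-2-en-1-yl)oxy]silane | CC(C)=CCO[Si](C)(C)C(C)(C)C | intermediate
15 | (E)-4-[(tert-butyldimethylsilyl)oxy]-2-methylbut-2-enal (not isolated) | CC(C)(C)[Si](C)(C)OC/C=C(\C)C=O | intermediate
16 | (E)-4-[(tert-butyldimethylsilyl)oxy]-2-methylbut-2-en-1-ol | CC(C)(C)[Si](C)(C)OC/C=C(\C)CO | intermediate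
17 | (E)-[(4-bromo-3-methylbut-2-en-1-yl)oxy](tert-butyl)dimethylsilane | CC(C)(C)[Si](C)(C)OC/C=C(\C)CBr | intermediate
18 | α-lithio derivative of sulfone 12, lithium at the carbon bearing sulfur (not isolated) | [Li]C(S(=O)(=O)c1ccccc1)/C=C(\C)CC[C@@H]1C(C)=CCCC1(C)C | intermediate
19 | tert-butyldimethyl{[(2E,6E)-3,7-dimethyl-5-(phenylsulfonyl)-9-[(S)-2,6,6-trimethylcyclohex-2-en-1-yl]nona-2,6-dien-1-yl]oxy}silane, mixture of C5 epimers | CC(C)(C)[Si](C)(C)OC/C=C(\C)CC(S(=O)(=O)c1ccccc1)/C=C(\C)CC[C@@H]1C(C)=CCCC1(C)C | intermediate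
20 | tert-butyldimethyl{[(2E,6E)-3,7-dimethyl-9-[(S)-2,6,6-trimethylcyclohex-2-en-1-yl]nona-2,6-dien-1-yl]oxy}silane | CC(C)(C)[Si](C)(C)OC/C=C(\C)CC/C=C(\C)CC[C@@H]1C(C)=CCCC1(C)C | intermediate
21 | (2E,6E)-3,7-dimethyl-9-[(S)-2,6,6-trimethylcyclohex-2-en-1-yl]nona-2,6-dien-1-ol | OC/C=C(\C)CC/C=C(\C)CC[C@@H]1C(C)=CCCC1(C)C | intermediate
22 | linoleic acid, (9Z,12Z)-octadeca-9,12-dienoic acid | CCCCC/C=C\C/C=C\CCCCCCCC(=O)O | starting material
23 | O-[(9Z,12Z)-octadeca-9,12-dienoyl]-N,N′-dicyclohexylisourea (not isolated) | CCCCC/C=C\C/C=C\CCCCCCCC(=O)OC(=NC1CCCCC1)NC1CCCCC1 | intermediate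
24 | (2E,6E)-3,7-dimethyl-9-[(S)-2,6,6-trimethylcyclohex-2-en-1-yl]nona-2,6-dien-1-yl (9Z,12Z)-octadeca-9,12-dienoate | CCCCC/C=C\C/C=C\CCCCCCCC(=O)OC/C=C(\C)CC/C=C(\C)CC[C@@H]1C(C)=CCCC1(C)C | target

**Step count**
Total: 13 steps. Longest linear sequence: 10 steps (steps 1–6, then 10–13); the C5 branch (steps 7–9) joins at step 10.

**Steps most likely to fail**

Step 10 (key alkylation). What may go wrong: proton transfer from the mono-alkylated sulfone to unreacted carbanion followed by a second alkylation, or a slow substitution that lets the bromide decompose by elimination. The fallback forms the same C4–C5 bond with reversed polarity and without sulfur; it sets out from bromide 10 and comes back to the route at dienol 21. The dianion of methyl acetoacetate (NaH, then n-BuLi, THF, 0 °C) is alkylated at its terminal carbon by 10 to give methyl (S,E)-7-methyl-3-oxo-9-(2,6,6-trimethylcyclohex-2-en-1-yl)non-6-enoate F1. The sodium enolate of this β-keto ester with ClP(O)(OEt)2 (Et2O, 0 °C) should give the enol phosphate methyl (2Z,6E)-3-[(diethoxyphosphoryl)oxy]-7-methyl-9-[(S)-2,6,6-trimethylcyclohex-2-en-1-yl]nona-2,6-dienoate F2. Me2CuLi (Et2O, −78 → −45 °C) should replace the phosphate by methyl with retention to give methyl (2E,6E)-3,7-dimethyl-9-[(S)-2,6,6-trimethylcyclohex-2-en-1-yl]nona-2,6-dienoate F3, and i-Bu2AlH (CH2Cl2, −78 °C) reduces this ester to 21.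

Step 11 (desulfonylation). What may go wrong: hydride capture at the more substituted allyl terminus C7, which moves the alkene to C5=C6, or syn–anti interconversion of the π-allyl intermediate, which erodes the E geometry at C6=C7. The fallback uses electron-transfer cleavage on the free alcohol in place of π-allyl hydride capture; it sets out from 19 and comes back at 21. Bu4NF in THF removes the silyl group to give (2E,6E)-3,7-dimethyl-5-(phenylsulfonyl)-9-[(S)-2,6,6-trimethylcyclohex-2-en-1-yl]nona-2,6-dien-1-ol F4. Lithium in ethylamine/THF at −78 °C then cleaves the C5–S bond by two single-electron transfers to give 21 directly; the allylic C1–O bond is shielded as its lithium alkoxide.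

Step 8 (allylic oxidation). What may go wrong: over-oxidation past the alcohol, incomplete conversion, or loss of the silyl ether under the acidic selenium conditions. The fallback builds C2=C3 by olefination in place of C–H oxidation; it sets out from 14 and comes back at 16. Ozonolysis of 14 (O3, CH2Cl2, −78 °C; Me2S) gives (tert-butyldimethylsilyloxy)acetaldehyde F5. Wittig reaction with the stabilised ylide ethyl 2-(triphenylphosphoranylidene)propanoate (CH2Cl2, rt) should give ethyl (E)-4-[(tert-butyldimethylsilyl)oxy]-2-methylbut-2-enoate F6, and i-Bu2AlH (CH2Cl2, −78 °C) reduces this ester to 16.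

**Further compounds**
F1 | step 10 | methyl (S,E)-7-methyl-3-oxo-9-(2,6,6-trimethylcyclohex-2-en-1-yl)non-6-enoate | COC(=O)CC(=O)CC/C=C(\C)CC[C@@H]1C(C)=CCCC1(C)C
F2 | step 10 | methyl (2Z,6E)-3-[(diethoxyphosphoryl)oxy]-7-methyl-9-[(S)-2,6,6-trimethylcyclohex-2-en-1-yl]nona-2,6-dienoate | COC(=O)/C=C(\OP(=O)(OCC)OCC)CC/C=C(\C)CC[C@@H]1C(C)=CCCC1(C)C
F3 | step 10 | methyl (2E,6E)-3,7-dimethyl-9-[(S)-2,6,6-trimethylcyclohex-2-en-1-yl]nona-2,6-dienoate | COC(=O)/C=C(\C)CC/C=C(\C)CC[C@@H]1C(C)=CCCC1(C)C
F4 | step 11 | (2E,6E)-3,7-dimethyl-5-(phenylsulfonyl)-9-[(S)-2,6,6-trimethylcyclohex-2-en-1-yl]nona-2,6-dien-1-ol, mixture of C5 epimers | OC/C=C(\C)CC(S(=O)(=O)c1ccccc1)/C=C(\C)CC[C@@H]1C(C)=CCCC1(C)C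
F5 | step 8 | (tert-butyldimethylsilyloxy)acetaldehyde | CC(C)(C)[Si](C)(C)OCC=O
F6 | step 8 | ethyl (E)-4-[(tert-butyldimethylsilyl)oxy]-2-methylbut-2-enoate | CCOC(=O)/C(C)=C/CO[Si](C)(C)C(C)(C)C
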